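The two flavan units each carry cis-disposed C2–aryl and C3–O bonds on ring C, and both C2 atoms are bonded directly to the biaryl rings B and B'. Ring C is therefore opened at O1–C8a, which turns each cis pair into a syn 1,2-diol, and both C2–C3 bonds are cut back to one biaryl-2,2'-dicarbaldehyde. One auxiliary-controlled double glycolate aldol addition then forms both C2–C3 bonds and all four stereocentres, with the acyl carbons as the future C4 atoms. Its precursor is the pentabenzylated biphenyl dialdehyde, made by Suzuki–Miyaura coupling, plus two equivalents of an (S)-benzyloxazolidinone allyloxyacetyl imide. Rings A are added later as aryl Grignard reagents and closed by copper-catalysed etherification.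

Key step: step 9

Assumption: the given structure does not define the sense of the biaryl axis; the key step should give both axial diastereomers, which are separated there, and the later numbers mean the series that leads to material identical with natural theasinensin F (chiroptical comparison), the chemistry being the same for either.

Step 1
Reactants: 1 3,4-bis(benzyloxy)benzaldehyde
Product: 2 4,5-bis(benzyloxy)-2-bromobenzaldehyde
Conditions: Br2, NaOAc, AcOH, rt
Reagents that add atoms: bromine, BrBr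
Why: Electrophilic aromatic bromination: with both phenols already benzylated the ring should be attacked para to the 3-benzyloxy group, ortho to the formyl group, whereas a free catechol would brominate next to a hydroxyl.

Step 2
Reactants: 2 4,5-bis(benzyloxy)-2-bromobenzaldehyde
Product: 3 4,5-bis(benzyloxy)-2-(4,4,5,5-tetramethyl-1,3,2-dioxaborolan-2-yl)benzaldehyde
Conditions: B2pin2, Pd(dppf)Cl2 (5 mol %), KOAc, 1,4-dioxane, 90 °C
Reagents that add atoms: bis(pinacolato)diboron, CC1(C)OB(OC1(C)C)B1OC(C)(C)C(C)(C)O1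
Why: Miyaura borylation: the palladium-catalysed coupling of an aryl bromide with B2pin2 under acetate base tolerates the ortho formyl group and gives a pinacol ester that resists protodeboronation better than the free boronic acid.

Step 3
Reactants: 4 3,4,5-trihydroxybenzaldehyde
Product: 5 3,4,5-tris(benzyloxy)benzaldehyde
Conditions: BnBr, K2CO3, DMF, 60 °C, under N2
Reagents that add atoms: benzyl bromide, BrCc1ccccc1
Why: Williamson ether synthesis: the three phenoxides are alkylated by benzyl bromide under carbonate base, with air excluded because pyrogallols oxidise in base.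

Step 4
Reactants: 5 3,4,5-tris(benzyloxy)benzaldehyde
Product: 6 3,4,5-tris(benzyloxy)-2-bromobenzaldehyde
Conditions: NBS, MeCN, 50 °C
Reagents that add atoms: N-bromosuccinimide, O=C1CCC(=O)N1Br
Why: Electrophilic aromatic bromination: C2 (equivalent to C6) is the only free ring position and is activated ortho and para by benzyloxy groups, as in the NBS bromination of 3,4,5-trialkoxybenzaldehydes.

Step 5
Reactants: 3 4,5-bis(benzyloxy)-2-(4,4,5,5-tetramethyl-1,3,2-dioxaborolan-2-yl)benzaldehyde; 6 3,4,5-tris(benzyloxy)-2-bromobenzaldehyde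
Product: 7 4,4',5,5',6-pentakis(benzyloxy)biphenyl-2,2'-dicarbaldehyde (racemic about the axis)
Conditions: Pd(OAc)2 (5 mol %), SPhos, K3PO4, toluene/H2O, 90 °C
Reagents that add atoms: none
Why: Suzuki–Miyaura cross-coupling: the SPhos-ligated palladium catalyst is suited to biaryls with three ortho substituents, the bromide is activated by its ortho formyl group, and the less hindered ring is placed on boron to keep transmetalation fast.

Step 6
Reactants: 8 2-(allyloxy)acetic acid; 9 (S)-4-benzyloxazolidin-2-one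
Product: 11 (S)-3-(allyloxyacetyl)-4-benzyloxazolidin-2-one, via allyloxyacetic pivalic anhydride 10 (not isolated)
Conditions: PivCl, Et3N, THF, −20 °C; then 9, LiCl, −20 °C → rt
Reagents that add atoms: none
Why: N-acylation of the oxazolidinone by a mixed pivalic anhydride under LiCl/Et3N: attack should occur at the less hindered allyloxyacetyl carbonyl, and the stereocentre of 9 is not involved.

Step 7
Reactants: 12 5-bromoresorcinol (5-bromobenzene-1,3-diol)
Product: 13 1,3-bis(benzyloxy)-5-bromobenzene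
Conditions: BnBr, K2CO3, DMF, 60 °C
Reagents that add atoms: benzyl bromide, BrCc1ccccc1
Why: Williamson ether synthesis of both phenols, giving the ring A unit with the same benzyl protection as the rest of the molecule.

Step 8
Reactants: 13 1,3-bis(benzyloxy)-5-bromobenzene
Product: 14 1,5-bis(benzyloxy)-3-bromo-2-iodobenzene
Conditions: NIS, TFA (cat.), MeCN, rt
Reagents that add atoms: N-iodosuccinimide, O=C1CCC(=O)N1I
Why: Electrophilic iodination: attack is expected para to one benzyloxy group and ortho to the other, next to bromine, because the site between the two benzyloxy groups is more hindered; the iodide later directs metal exchange to this carbon alone.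

Step 9
Reactants: 7 4,4',5,5',6-pentakis(benzyloxy)biphenyl-2,2'-dicarbaldehyde; 11 (S)-3-(allyloxyacetyl)-4-benzyloxazolidin-2-one (two equivalents react, three are used)
Product: 17 bis-syn glycolate aldol adduct [the biphenyl of 7 bearing at C2 and C2' a (1R,2S)-2-(allyloxy)-1-hydroxy-3-oxo-3-[(S)-4-benzyl-2-oxooxazolidin-3-yl]propyl chain; (2S,3R) in each acyl chain; one axial diastereomer after chromatography], via dibutylboron Z-enolate 15 (not isolated), via bis(dibutylboryl) aldolate 16 (not isolated)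
Conditions: 11 (3 equiv), Bu2BOTf, Et3N, CH2Cl2, −78 → 0 °C; 7, −78 → 0 °C; then pH 7 buffer, MeOH, H2O2, 0 °C; chromatographic separation of the two axial diastereomers
Reagents that add atoms: none
Why: The imide is soft-enolised by Bu2BOTf/Et3N to the Z dibutylboron enolate 15, which adds to each formyl group of 7 through a closed chair transition state; the closest known reaction type is the boron-mediated Evans syn glycolate aldol addition of N-acyloxazolidinones to aromatic aldehydes. No ring is closed: the step forms the two C2–C3 bonds (flavan numbering), and the acyl carbons become the two C4 atoms. In each half the Z enolate geometry with the aldehyde aryl group equatorial fixes the syn relation between the carbinol carbon (future C2) and the allyloxy carbon (future C3). The benzyl group of the (S)-auxiliary, with the imide dipoles opposed, shields one enolate face, so both centres should have the absolute sense that becomes (2R,3R) in the flavan. The selectivity needed is reagent control at both aldehydes regardless of the racemic axis, secured because the controlling element sits in the enolate and not in 7; two axial diastereomers with identical carbon stereocentres are therefore expected and are separated. Excess enolate and the oxidative work-up should drive the second addition and free both carbinols from boron.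

Step 10
Reactants: 17 bis-syn glycolate aldol adduct
Product: 18 bis(tert-butyldimethylsilyl) ether of 17 (both carbinol oxygens silylated)
Conditions: TBSOTf, 2,6-lutidine, CH2Cl2, 0 °C
Reagents that add atoms: tert-butyldimethylsilyl trifluoromethanesulfonate, CC(C)(C)[Si](C)(C)OS(=O)(=O)C(F)(F)F
Why: Silyl ether formation: TBSOTf with 2,6-lutidine silylates hindered secondary benzylic alcohols without retro-aldol cleavage and masks the future O1 oxygens during the redox steps.

Step 11
Reactants: 18 bis(tert-butyldimethylsilyl) ether of 17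
Product: 19 bis(primary alcohol) [the biphenyl bearing at C2 and C2' a (1R,2R)-2-(allyloxy)-1-(tert-butyldimethylsilyloxy)-3-hydroxypropyl chain]
Conditions: LiBH4, MeOH (2 equiv), THF, 0 °C
Reagents that add atoms: none
Why: Reductive cleavage of the N-acyloxazolidinone: LiBH4 reduces the exocyclic imide carbonyl to the primary alcohol and releases the auxiliary for recovery, while ethers are inert and no stereocentre is touched.

Step 12
Reactants: 19 bis(primary alcohol)
Product: 20 dialdehyde [the biphenyl bearing at C2 and C2' a (1R,2S)-2-(allyloxy)-1-(tert-butyldimethylsilyloxy)-3-oxopropyl chain]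
Conditions: DMP, CH2Cl2, 0 °C → rt; used crude at once
Reagents that add atoms: none
Why: Dess–Martin oxidation: the primary alcohols are oxidised under non-enolising conditions, so the α-alkoxy centres (future C3) should not epimerise.

Step 13
Reactants: 20 dialdehyde; 14 1,5-bis(benzyloxy)-3-bromo-2-iodobenzene (two equivalents react, three are used)
Product: 22 bis(C4 carbinol) [20 in which each formyl group has become CH(OH)-[2-bromo-4,6-bis(benzyloxy)phenyl]; mixture of C4 epimers], via aryl Grignard reagent 21 (not isolated)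
Conditions: 14, iPrMgCl·LiCl, THF, −40 °C; then 20, −40 → −10 °C
Reagents that add atoms: none
Why: Iodine–magnesium exchange followed by Grignard addition: the iodide exchanges selectively over the bromide at −40 °C, where the ortho-bromoaryl Grignard reagent should not yet collapse to an aryne, and the new C4 carbinol centres do not matter because C4 later becomes CH2.

Step 14
Reactants: 22 bis(C4 carbinol)
Product: 23 tetraol (22 without the two silyl groups; free C2 and C4 hydroxyls in each half)
Conditions: TBAF, THF, 0 °C → rt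
Reagents that add atoms: none
Why: Fluoride-mediated desilylation: TBAF removes the silyl groups wherever migration may have placed them and leaves benzyl ethers, allyl ethers and aryl bromides untouched.

Step 15
Reactants: 23 tetraol
Product: 24 bis(flavan-4-ol) [two (2R,3R)-3-(allyloxy)-5,7-bis(benzyloxy)chroman-4-ol units, 2,3-cis, C4 epimers, bonded through C2 to C2 and C2' of the pentakis(benzyloxy)biphenyl]
Conditions: CuI (30 mol %), 1,10-phenanthroline, Cs2CO3, toluene, 110 °C, under Ar
Reagents that add atoms: none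
Why: Intramolecular Ullmann-type copper-catalysed C–O coupling: each C2 alkoxide displaces the ortho bromide of ring A in a six-membered closure (the C4 hydroxyl could only form a four-membered ring), and since the C2–O bond is never broken the configuration is retained and each syn pair becomes 2,3-cis.

Step 16
Reactants: 24 bis(flavan-4-ol)
Product: 25 bis-flavan [two (2R,3R)-3-(allyloxy)-5,7-bis(benzyloxy)chroman units, 2,3-cis, bonded through C2 to C2 and C2' of the pentakis(benzyloxy)biphenyl]
Conditions: Et3SiH, TFA, CH2Cl2, −20 → 0 °C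
Reagents that add atoms: none
Why: Ionic hydrogenation: acid ionises each C4 carbinol to a cation stabilised by O1 and the 5- and 7-benzyloxy groups of ring A, which takes hydride from the silane as in the reduction of flavan-3,4-diols to flavan-3-ols, so all C4 epimers converge and C2 and C3 are not involved.

Step 17
Reactants: 25 bis-flavan
Product: 27 bis(flavan-3-ol) [25 with both C3 hydroxyls free; (2R,3R) in each chroman], via bis(prop-1-enyl) ether 26 (not isolated)
Conditions: [Ir(cod)(PMePh2)2]PF6 (H2-activated, then degassed), THF, rt; then 1 M aq HCl, THF, rt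
Reagents that add atoms: none
Why: Allyl ether cleavage by isomerisation and hydrolysis: the cationic iridium hydride shifts the double bond to give prop-1-enyl ethers, which mild aqueous acid hydrolyses to the C3 alcohols without affecting the benzyl ethers.

Step 18
Reactants: 27 bis(flavan-3-ol); 28 3,4,5-tris(benzyloxy)benzoic acid (two equivalents react)
Product: 29 pentadeca-O-benzyl theasinensin F (27 esterified at both C3 oxygens with the 3,4,5-tris(benzyloxy)benzoyl group)
Conditions: DCC, DMAP, CH2Cl2, rt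
Reagents that add atoms: none
Why: Steglich esterification: the DMAP-activated acyl group acylates the hindered axial C3 hydroxyls with retention, because the C3–O bonds are not broken.

Step 19
Reactants: 29 pentadeca-O-benzyl theasinensin F
Product: 30 theasinensin F
Conditions: H2 (1 atm), Pd(OH)2/C, THF/MeOH, rt; work-up under Ar
Reagents that add atoms: none
Why: Catalytic hydrogenolysis: all fifteen aryl benzyl ethers should be cleaved under neutral conditions that leave the gallate esters, the pyran rings and the four stereocentres intact, as in the final step of galloylated catechin syntheses.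

Compound list

1 | 3,4-bis(benzyloxy)benzaldehyde | O=Cc1ccc(OCc2ccccc2)c(OCc2ccccc2)c1 | starting material
2 | 4,5-bis(benzyloxy)-2-bromobenzaldehyde | O=Cc1cc(OCc2ccccc2)c(OCc2ccccc2)cc1Br | intermediate
3 | 4,5-bis(benzyloxy)-2-(4,4,5,5-tetramethyl-1,3,2-dioxaborolan-2-yl)benzaldehyde | O=Cc1cc(OCc2ccccc2)c(OCc2ccccc2)cc1B1OC(C)(C)C(C)(C)O1 | intermediate
4 | 3,4,5-trihydroxybenzaldehyde | O=Cc1cc(O)c(O)c(O)c1 | starting material
5 | 3,4,5-tris(benzyloxy)benzaldehyde | O=Cc1cc(OCc2ccccc2)c(OCc2ccccc2)c(OCc2ccccc2)c1 | intermediate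
6 | 3,4,5-tris(benzyloxy)-2-bromobenzaldehyde | O=Cc1cc(OCc2ccccc2)c(OCc2ccccc2)c(OCc2ccccc2)c1Br | intermediate
7 | 4,4',5,5',6-pentakis(benzyloxy)biphenyl-2,2'-dicarbaldehyde (racemic axis) | O=Cc1cc(OCc2ccccc2)c(OCc2ccccc2)cc1-c1c(C=O)cc(OCc2ccccc2)c(OCc2ccccc2)c1OCc1ccccc1 | intermediate
8 | 2-(allyloxy)acetic acid | C=CCOCC(=O)O | starting material
9 | (S)-4-benzyloxazolidin-2-one | O=C1N[C@@H](Cc2ccccc2)CO1 | starting material
10 | allyloxyacetic pivalic anhydride | C=CCOCC(=O)OC(=O)C(C)(C)C | intermediate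
11 | (S)-3-(allyloxyacetyl)-4-benzyloxazolidin-2-one | C=CCOCC(=O)N1C(=O)OC[C@@H]1Cc1ccccc1 | intermediate
12 | 5-bromoresorcinol | Oc1cc(O)cc(Br)c1 | starting material
13 | 1,3-bis(benzyloxy)-5-bromobenzene | Brc1cc(OCc2ccccc2)cc(OCc2ccccc2)c1 | intermediate
14 | 1,5-bis(benzyloxy)-3-bromo-2-iodobenzene | Ic1c(Br)cc(OCc2ccccc2)cc1OCc1ccccc1 | intermediate
15 | dibutylboron Z-enolate of 11, (S,Z)-3-[2-(allyloxy)-1-(dibutylboryloxy)vinyl]-4-benzyloxazolidin-2-one | C=CCO/C=C(\OB(CCCC)CCCC)N1C(=O)OC[C@@H]1Cc1ccccc1 | intermediate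
16 | bis(dibutylboryl) aldolate of 17 | CCCCB(CCCC)O[C@@H]([C@H](OCC=C)C(=O)N1C(=O)OC[C@@H]1Cc1ccccc1)c1cc(OCc2ccccc2)c(OCc2ccccc2)cc1-c1c([C@@H](OB(CCCC)CCCC)[C@H](OCC=C)C(=O)N2C(=O)OC[C@@H]2Cc2ccccc2)cc(OCc2ccccc2)c(OCc2ccccc2)c1OCc1ccccc1 | intermediate
17 | bis-syn glycolate aldol adduct: 4,4',5,5',6-pentakis(benzyloxy)biphenyl bearing at C2 and C2' a (1R,2S)-2-(allyloxy)-1-hydroxy-3-oxo-3-[(S)-4-benzyl-2-oxooxazolidin-3-yl]propyl chain, (2S,3R) in each acyl chain, one axial diastereomer (axis not expressed in the string) | O[C@@H]([C@H](OCC=C)C(=O)N1C(=O)OC[C@@H]1Cc1ccccc1)c1cc(OCc2ccccc2)c(OCc2ccccc2)cc1-c1c([C@@H](O)[C@H](OCC=C)C(=O)N2C(=O)OC[C@@H]2Cc2ccccc2)cc(OCc2ccccc2)c(OCc2ccccc2)c1OCc1ccccc1 | intermediate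
18 | bis(tert-butyldimethylsilyl) ether of 17 | CC(C)(C)[Si](C)(C)O[C@@H]([C@H](OCC=C)C(=O)N1C(=O)OC[C@@H]1Cc1ccccc1)c1cc(OCc2ccccc2)c(OCc2ccccc2)cc1-c1c([C@@H](O[Si](C)(C)C(C)(C)C)[C@H](OCC=C)C(=O)N2C(=O)OC[C@@H]2Cc2ccccc2)cc(OCc2ccccc2)c(OCc2ccccc2)c1OCc1ccccc1 | intermediate
19 | bis(primary alcohol): the biphenyl bearing at C2 and C2' a (1R,2R)-2-(allyloxy)-1-(tert-butyldimethylsilyloxy)-3-hydroxypropyl chain | CC(C)(C)[Si](C)(C)O[C@@H]([C@H](OCC=C)CO)c1cc(OCc2ccccc2)c(OCc2ccccc2)cc1-c1c([C@@H](O[Si](C)(C)C(C)(C)C)[C@H](OCC=C)CO)cc(OCc2ccccc2)c(OCc2ccccc2)c1OCc1ccccc1 | intermediate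
20 | dialdehyde: the biphenyl bearing at C2 and C2' a (1R,2S)-2-(allyloxy)-1-(tert-butyldimethylsilyloxy)-3-oxopropyl chain | CC(C)(C)[Si](C)(C)O[C@@H]([C@H](OCC=C)C=O)c1cc(OCc2ccccc2)c(OCc2ccccc2)cc1-c1c([C@@H](O[Si](C)(C)C(C)(C)C)[C@H](OCC=C)C=O)cc(OCc2ccccc2)c(OCc2ccccc2)c1OCc1ccccc1 | intermediate
21 | [2-bromo-4,6-bis(benzyloxy)phenyl]magnesium chloride | Cl[Mg]c1c(Br)cc(OCc2ccccc2)cc1OCc1ccccc1 | intermediate
22 | bis(C4 carbinol): 20 with each formyl group converted into CH(OH)-[2-bromo-4,6-bis(benzyloxy)phenyl], C4 epimers, other centres as in 20 | CC(C)(C)[Si](C)(C)O[C@@H]([C@H](OCC=C)C(O)c1c(Br)cc(OCc2ccccc2)cc1OCc1ccccc1)c1cc(OCc2ccccc2)c(OCc2ccccc2)cc1-c1c([C@@H](O[Si](C)(C)C(C)(C)C)[C@H](OCC=C)C(O)c2c(Br)cc(OCc3ccccc3)cc2OCc2ccccc2)cc(OCc2ccccc2)c(OCc2ccccc2)c1OCc1ccccc1 | intermediate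
23 | tetraol: 22 without the silyl groups | O[C@@H]([C@H](OCC=C)C(O)c1c(Br)cc(OCc2ccccc2)cc1OCc1ccccc1)c1cc(OCc2ccccc2)c(OCc2ccccc2)cc1-c1c([C@@H](O)[C@H](OCC=C)C(O)c2c(Br)cc(OCc3ccccc3)cc2OCc2ccccc2)cc(OCc2ccccc2)c(OCc2ccccc2)c1OCc1ccccc1 | intermediate
24 | bis(flavan-4-ol): two (2R,3R)-3-(allyloxy)-5,7-bis(benzyloxy)chroman-4-ol units (2,3-cis, C4 epimers) bonded through C2 to C2 and C2' of 4,4',5,5',6-pentakis(benzyloxy)biphenyl | C=CCO[C@@H]1C(O)c2c(OCc3ccccc3)cc(OCc3ccccc3)cc2O[C@@H]1c1cc(OCc2ccccc2)c(OCc2ccccc2)cc1-c1c([C@H]2Oc3cc(OCc4ccccc4)cc(OCc4ccccc4)c3C(O)[C@H]2OCC=C)cc(OCc2ccccc2)c(OCc2ccccc2)c1OCc1ccccc1 | intermediate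
25 | bis-flavan: two (2R,3R)-3-(allyloxy)-5,7-bis(benzyloxy)chroman units (2,3-cis) bonded through C2 to C2 and C2' of the pentakis(benzyloxy)biphenyl | C=CCO[C@@H]1Cc2c(OCc3ccccc3)cc(OCc3ccccc3)cc2O[C@@H]1c1cc(OCc2ccccc2)c(OCc2ccccc2)cc1-c1c([C@H]2Oc3cc(OCc4ccccc4)cc(OCc4ccccc4)c3C[C@H]2OCC=C)cc(OCc2ccccc2)c(OCc2ccccc2)c1OCc1ccccc1 | intermediate
26 | bis[(E)-prop-1-enyl] ether corresponding to 25 | C/C=C/O[C@@H]1Cc2c(OCc3ccccc3)cc(OCc3ccccc3)cc2O[C@@H]1c1cc(OCc2ccccc2)c(OCc2ccccc2)cc1-c1c([C@H]2Oc3cc(OCc4ccccc4)cc(OCc4ccccc4)c3C[C@H]2O/C=C/C)cc(OCc2ccccc2)c(OCc2ccccc2)c1OCc1ccccc1 | intermediate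
27 | bis(flavan-3-ol): 25 with both C3 hydroxyls free, (2R,3R) in each chroman | O[C@@H]1Cc2c(OCc3ccccc3)cc(OCc3ccccc3)cc2O[C@@H]1c1cc(OCc2ccccc2)c(OCc2ccccc2)cc1-c1c([C@H]2Oc3cc(OCc4ccccc4)cc(OCc4ccccc4)c3C[C@H]2O)cc(OCc2ccccc2)c(OCc2ccccc2)c1OCc1ccccc1 | intermediate
28 | 3,4,5-tris(benzyloxy)benzoic acid | OC(=O)c1cc(OCc2ccccc2)c(OCc2ccccc2)c(OCc2ccccc2)c1 | starting material
29 | pentadeca-O-benzyl theasinensin F: 27 esterified at both C3 oxygens with 3,4,5-tris(benzyloxy)benzoyl | O=C(O[C@@H]1Cc2c(OCc3ccccc3)cc(OCc3ccccc3)cc2O[C@@H]1c1cc(OCc2ccccc2)c(OCc2ccccc2)cc1-c1c([C@H]2Oc3cc(OCc4ccccc4)cc(OCc4ccccc4)c3C[C@H]2OC(=O)c2cc(OCc3ccccc3)c(OCc3ccccc3)c(OCc3ccccc3)c2)cc(OCc2ccccc2)c(OCc2ccccc2)c1OCc1ccccc1)c1cc(OCc2ccccc2)c(OCc2ccccc2)c(OCc2ccccc2)c1 | intermediate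
30 | theasinensin F, (2R,3R) in both flavan units | O=C(O[C@@H]1Cc2c(O)cc(O)cc2O[C@@H]1c1cc(O)c(O)cc1-c1c([C@H]2Oc3cc(O)cc(O)c3C[C@H]2OC(=O)c2cc(O)c(O)c(O)c2)cc(O)c(O)c1O)c1cc(O)c(O)c(O)c1 | target

Total step count: 19 (eight before the key step, the key step, ten after it).
Longest linear sequence: 14 steps (steps 1, 2, 5 and 9 to 19 from compound 1; equally steps 3, 4, 5 and 9 to 19 from compound 4).

Steps most likely to fail

1. Step 9. After the first addition the boron aldolate may add to the neighbouring formyl group across the biaryl (a seven-membered hemiacetal) and stall the second addition. The axis may also oppose the auxiliary in one half and lower facial selectivity, or the two axial diastereomers may not separate. Fallback: the stereocentres are made before the biaryl bond, so that no second aldehyde and no axis are present during the aldol addition. Setting out from 2, the enolate 15 under the conditions of step 9 should give the mono-aldol adduct (S)-3-[(2S,3R)-2-(allyloxy)-3-[4,5-bis(benzyloxy)-2-bromophenyl]-3-hydroxypropanoyl]-4-benzyloxazolidin-2-one F1. Silylation (TBSOTf, 2,6-lutidine) gives its tert-butyldimethylsilyl ether F2, and Miyaura borylation (B2pin2, Pd(dppf)Cl2, KOAc, dioxane) gives the pinacol boronate F3. Setting out from 6, the same aldol addition gives the 3,4,5-tris(benzyloxy)-2-bromophenyl adduct F4, which is silylated to its tert-butyldimethylsilyl ether F5. Suzuki–Miyaura coupling of F3 with F5 (Pd(OAc)2, SPhos, K3PO4, toluene, 90 °C) then returns to the route at 18, again as two axial diastereomers to be separated.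

2. Step 15. Arylation of the hindered C2 alkoxide may be slower than loss of bromine by reduction, with the free C4 carbinol of the 1,3-diol binding the copper or serving as a hydride source; the two closures may also stop after the first. Fallback: the C4 oxygen is removed first and the ring is closed under palladium catalysis on a substrate with one hydroxyl per half. Setting out from 22, ionic reduction (Et3SiH, BF3·OEt2, CH2Cl2, −78 °C; the silyl group keeps C2 from ionising) should give the C4-methylene bis(silyl ether) F6. TBAF then gives the C4-methylene diol F7, and intramolecular Buchwald–Hartwig etherification (Pd(OAc)2, 2-(di-tert-butylphosphino)-1,1'-binaphthyl, Cs2CO3, toluene, 80 °C) closes both pyran rings with retention at C2, coming back to the route at 25.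

3. Step 13. The ortho-bromoaryl Grignard reagent may lose magnesium halide to an aryne before it adds, or act as a base toward the hindered α-alkoxy aldehyde, which would epimerise the future C3 centres or leave one aldehyde unreacted. Fallback: a ring A nucleophile that cannot eliminate at low temperature is used, and ring C is closed by nucleophilic aromatic substitution instead of copper catalysis. 1,3-Bis(benzyloxy)-5-fluorobenzene F8 (from commercial 5-fluororesorcinol, BnBr, K2CO3) is lithiated between fluorine and benzyloxy (n-BuLi, THF, −78 °C) to [2-fluoro-4,6-bis(benzyloxy)phenyl]lithium F9. Setting out from 20, addition of this reagent at −78 °C should give the fluoro analogue of 22 F10, and TBAF gives the fluoro analogue of 23 F11. KN(SiMe3)2 (THF/DMF, 0 → 60 °C) then displaces fluoride by the C2 alkoxides, and the route is rejoined at 24.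

Further compounds

F1 | step 9 | (S)-3-[(2S,3R)-2-(allyloxy)-3-[4,5-bis(benzyloxy)-2-bromophenyl]-3-hydroxypropanoyl]-4-benzyloxazolidin-2-one | O[C@@H]([C@H](OCC=C)C(=O)N1C(=O)OC[C@@H]1Cc1ccccc1)c1cc(OCc2ccccc2)c(OCc2ccccc2)cc1Br
F2 | step 9 | tert-butyldimethylsilyl ether of F1 | CC(C)(C)[Si](C)(C)O[C@@H]([C@H](OCC=C)C(=O)N1C(=O)OC[C@@H]1Cc1ccccc1)c1cc(OCc2ccccc2)c(OCc2ccccc2)cc1Br
F3 | step 9 | pinacol boronate from F2 | CC(C)(C)[Si](C)(C)O[C@@H]([C@H](OCC=C)C(=O)N1C(=O)OC[C@@H]1Cc1ccccc1)c1cc(OCc2ccccc2)c(OCc2ccccc2)cc1B1OC(C)(C)C(C)(C)O1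
F4 | step 9 | (S)-3-[(2S,3R)-2-(allyloxy)-3-[3,4,5-tris(benzyloxy)-2-bromophenyl]-3-hydroxypropanoyl]-4-benzyloxazolidin-2-one | O[C@@H]([C@H](OCC=C)C(=O)N1C(=O)OC[C@@H]1Cc1ccccc1)c1cc(OCc2ccccc2)c(OCc2ccccc2)c(OCc2ccccc2)c1Br
F5 | step 9 | tert-butyldimethylsilyl ether of F4 | CC(C)(C)[Si](C)(C)O[C@@H]([C@H](OCC=C)C(=O)N1C(=O)OC[C@@H]1Cc1ccccc1)c1cc(OCc2ccccc2)c(OCc2ccccc2)c(OCc2ccccc2)c1Br
F6 | step 15 | C4-methylene bis(silyl ether): 22 with each C4 carbinol reduced to CH2 | CC(C)(C)[Si](C)(C)O[C@@H]([C@H](OCC=C)Cc1c(Br)cc(OCc2ccccc2)cc1OCc1ccccc1)c1cc(OCc2ccccc2)c(OCc2ccccc2)cc1-c1c([C@@H](O[Si](C)(C)C(C)(C)C)[C@H](OCC=C)Cc2c(Br)cc(OCc3ccccc3)cc2OCc2ccccc2)cc(OCc2ccccc2)c(OCc2ccccc2)c1OCc1ccccc1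
F7 | step 15 | C4-methylene diol: F6 without the silyl groups | O[C@@H]([C@H](OCC=C)Cc1c(Br)cc(OCc2ccccc2)cc1OCc1ccccc1)c1cc(OCc2ccccc2)c(OCc2ccccc2)cc1-c1c([C@@H](O)[C@H](OCC=C)Cc2c(Br)cc(OCc3ccccc3)cc2OCc2ccccc2)cc(OCc2ccccc2)c(OCc2ccccc2)c1OCc1ccccc1
F8 | step 13 | 1,3-bis(benzyloxy)-5-fluorobenzene | Fc1cc(OCc2ccccc2)cc(OCc2ccccc2)c1
F9 | step 13 | [2-fluoro-4,6-bis(benzyloxy)phenyl]lithium | [Li]c1c(F)cc(OCc2ccccc2)cc1OCc1ccccc1
F10 | step 13 | fluoro analogue of 22 (fluorine in place of each bromine) | CC(C)(C)[Si](C)(C)O[C@@H]([C@H](OCC=C)C(O)c1c(F)cc(OCc2ccccc2)cc1OCc1ccccc1)c1cc(OCc2ccccc2)c(OCc2ccccc2)cc1-c1c([C@@H](O[Si](C)(C)C(C)(C)C)[C@H](OCC=C)C(O)c2c(F)cc(OCc3ccccc3)cc2OCc2ccccc2)cc(OCc2ccccc2)c(OCc2ccccc2)c1OCc1ccccc1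
F11 | step 13 | fluoro analogue of 23 (fluorine in place of each bromine) | O[C@@H]([C@H](OCC=C)C(O)c1c(F)cc(OCc2ccccc2)cc1OCc1ccccc1)c1cc(OCc2ccccc2)c(OCc2ccccc2)cc1-c1c([C@@H](O)[C@H](OCC=C)C(O)c2c(F)cc(OCc3ccccc3)cc2OCc2ccccc2)cc(OCc2ccccc2)c(OCc2ccccc2)c1OCc1ccccc1
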